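**Plan**

- Retrosynthetic cuts: the formyl carbon on C6' (back to an enol triflate of a 1,3-dione, ring B at the cyclohexane level), then the ring bond C1'–C6', then the ether bond O–C1' (as a phenol alkylation), and on ring A the aryl–carboxyl and aryl–carbinol bonds.
- Enabling feature: in ring B the ether carbon C1' lies between the hydroxyl carbon C2' and the formyl-bearing carbon C6', with the methyl on C4' opposite. This is the substitution pattern of a symmetric 2-aryloxy-5-methylcyclohexane-1,3-dione.
- Forward order: ring A is completed first from 4-bromo-3-methoxyphenol (side chain by bromine–lithium exchange, carboxyl by directed ortho-metalation). Its phenol is alkylated with a bromomethyl ketone from 3-methylglutaric anhydride.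
- Ring B is closed on the ether oxygen by Dieckmann cyclisation, then taken through enol triflate, palladium-catalysed formylation and dehydrogenation to the hydroxybenzaldehyde; two deprotections finish.
- Stereochemistry: the only stereocentre, the (S)-carbinol, is set by Corey–Bakshi–Shibata reduction of the aryl ketone and carried as a silyl ether; no later step forms a cation or carbanion at that carbon.

Key step: step 12

Remark on the chemistry: the tetrahydropyranyl acetal carbon (compounds 2–10) and the methyl-bearing carbon of the six-carbon chain (compounds 13–21) are carried as unresolved epimeric mixtures, since neither centre is present in the target; 19 is written as the diketone although it should exist largely as its enol.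

**Route**

Step 1
Reactants: 1 4-bromo-3-methoxyphenol
Product: 2 2-(4-bromo-3-methoxyphenoxy)tetrahydro-2H-pyran (racemic acetal)
Conditions: 3,4-dihydro-2H-pyran, pyridinium p-toluenesulfonate (cat.), CH2Cl2, rt
Reagents that add atoms: 3,4-dihydro-2H-pyran, C1=COCCC1
Why: Acid-catalysed addition of the phenol to the enol ether (tetrahydropyranylation) masks the OH as an acetal that tolerates organolithiums and later serves as the directing group for ortho-lithiation.

Step 2
Reactants: 2 2-(4-bromo-3-methoxyphenoxy)tetrahydro-2H-pyran; 3 isovaleraldehyde (3-methylbutanal)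
Product: 5 1-[2-methoxy-4-(tetrahydro-2H-pyran-2-yloxy)phenyl]-3-methylbutan-1-ol (mixture of stereoisomers), via aryllithium 4 (not isolated)
Conditions: n-BuLi, THF, −78 °C; then 3, −78 °C → 0 °C; H2O
Reagents that add atoms: none
Why: Bromine–lithium exchange outruns any deprotonation at −78 °C and the aryllithium adds 1,2 to the aldehyde; the carbinol centre is left uncontrolled because the next step erases it.

Step 3
Reactants: 5 1-[2-methoxy-4-(tetrahydro-2H-pyran-2-yloxy)phenyl]-3-methylbutan-1-ol
Product: 6 1-[2-methoxy-4-(tetrahydro-2H-pyran-2-yloxy)phenyl]-3-methylbutan-1-one (racemic acetal)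
Conditions: Dess–Martin periodinane, NaHCO3, CH2Cl2, 0 °C → rt
Reagents that add atoms: none
Why: Dess–Martin oxidation of a secondary benzylic alcohol should be fast and, with bicarbonate buffering the liberated acetic acid, leaves the aryl acetal intact.

Step 4
Reactants: 6 1-[2-methoxy-4-(tetrahydro-2H-pyran-2-yloxy)phenyl]-3-methylbutan-1-one
Product: 7 (1S)-1-[2-methoxy-4-(tetrahydro-2H-pyran-2-yloxy)phenyl]-3-methylbutan-1-ol (epimers at the acetal carbon)
Conditions: (R)-Me-CBS oxazaborolidine [(3aR)-1-methyl-3,3-diphenyltetrahydro-1H,3H-pyrrolo[1,2-c][1,3,2]oxazaborole] (cat.), BH3·SMe2, THF, −20 °C; MeOH, then H2O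
Reagents that add atoms: none
Why: Corey–Bakshi–Shibata reduction with the aryl group as the large and the isobutyl group as the small substituent; the (R)-catalyst should deliver hydride to the Re face, as in the acetophenone to (S)-1-phenylethanol case, and so set the (S)-carbinol.

Step 5
Reactants: 7 (1S)-1-[2-methoxy-4-(tetrahydro-2H-pyran-2-yloxy)phenyl]-3-methylbutan-1-ol
Product: 8 tert-butyl{(1S)-1-[2-methoxy-4-(tetrahydro-2H-pyran-2-yloxy)phenyl]-3-methylbutoxy}dimethylsilane
Conditions: TBSCl, imidazole, DMF, rt
Reagents that add atoms: tert-butyldimethylsilyl chloride, CC(C)(C)[Si](C)(C)Cl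
Why: Standard imidazole-promoted silylation at oxygen does not touch the C–O bond of the stereocentre and gives an ether stable to alkyllithiums, alkoxide bases and the palladium step.

Step 6
Reactants: 8 tert-butyl{(1S)-1-[2-methoxy-4-(tetrahydro-2H-pyran-2-yloxy)phenyl]-3-methylbutoxy}dimethylsilane
Product: 10 tert-butyl 2-methoxy-3-[(1S)-1-(tert-butyldimethylsilyloxy)-3-methylbutyl]-6-(tetrahydro-2H-pyran-2-yloxy)benzoate, via aryllithium 9 (not isolated)
Conditions: n-BuLi, TMEDA, THF, −20 °C → 0 °C; then Boc2O, −78 °C → rt; H2O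
Reagents that add atoms: di-tert-butyl dicarbonate, CC(C)(C)OC(=O)OC(=O)OC(C)(C)C
Why: Directed ortho-metalation should occur at the one ring position flanked by both the acetal oxygen and the methoxy group (cooperative 1,3-directors), and acylation of the aryllithium by the dicarbonate gives the tert-butyl ester directly.

Step 7
Reactants: 10 tert-butyl 2-methoxy-3-[(1S)-1-(tert-butyldimethylsilyloxy)-3-methylbutyl]-6-(tetrahydro-2H-pyran-2-yloxy)benzoate
Product: 11 tert-butyl 6-hydroxy-2-methoxy-3-[(1S)-1-(tert-butyldimethylsilyloxy)-3-methylbutyl]benzoate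
Conditions: pyridinium p-toluenesulfonate (cat.), MeOH, rt
Reagents that add atoms: none
Why: Acid-catalysed transacetalisation to methanol removes the aryl tetrahydropyranyl acetal, which is far more labile than a secondary silyl ether or a tert-butyl ester, and the very weak acid should stay below what is needed to ionise the benzylic silyl ether.

Step 8
Reactants: 12 3-methylglutaric anhydride
Product: 13 5-methoxy-3-methyl-5-oxopentanoic acid (racemic)
Conditions: MeOH, reflux
Reagents that add atoms: methanol, CO
Why: Alcoholysis of a symmetric cyclic anhydride opens either carbonyl to the same half ester, which differentiates the two chain ends in one step.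

Step 9
Reactants: 13 5-methoxy-3-methyl-5-oxopentanoic acid
Product: 14 methyl 5-chloro-3-methyl-5-oxopentanoate (racemic)
Conditions: (COCl)2, DMF (cat.), CH2Cl2, 0 °C → rt
Reagents that add atoms: oxalyl chloride, O=C(Cl)C(=O)Cl
Why: Acid chloride formation through the Vilsmeier-type chloroiminium species is selective for the free acid and leaves the methyl ester alone.

Step 10
Reactants: 14 methyl 5-chloro-3-methyl-5-oxopentanoate
Product: 16 methyl 6-bromo-3-methyl-5-oxohexanoate (racemic), via diazoketone 15 (not isolated)
Conditions: TMSCHN2, THF/MeCN, 0 °C; then 48% aq. HBr, 0 °C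
Reagents that add atoms: (trimethylsilyl)diazomethane, C[Si](C)(C)C=[N+]=[N-]; hydrogen bromide, Br
Why: Acylation of the diazoalkane (first stage of the Arndt–Eistert sequence) gives the α-diazoketone, whose protonation and displacement of dinitrogen by bromide gives the bromomethyl ketone with the halogen only on the terminal carbon.

Step 11
Reactants: 11 tert-butyl 6-hydroxy-2-methoxy-3-[(1S)-1-(tert-butyldimethylsilyloxy)-3-methylbutyl]benzoate; 16 methyl 6-bromo-3-methyl-5-oxohexanoate
Product: 17 tert-butyl 2-methoxy-6-[(6-methoxy-4-methyl-2,6-dioxohexyl)oxy]-3-[(1S)-1-(tert-butyldimethylsilyloxy)-3-methylbutyl]benzoate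
Conditions: K2CO3, DMF, rt
Reagents that add atoms: none
Why: Williamson ether synthesis in which the phenoxide displaces the highly reactive α-bromoketone bromide, so the crowded ring-B ether oxygen is attached to an sp3 carbon, and the carbonate base is too weak to start ester condensations.

Step 12
Reactants: 17 tert-butyl 2-methoxy-6-[(6-methoxy-4-methyl-2,6-dioxohexyl)oxy]-3-[(1S)-1-(tert-butyldimethylsilyloxy)-3-methylbutyl]benzoate
Product: 19 tert-butyl 2-methoxy-6-[(4-methyl-2,6-dioxocyclohexyl)oxy]-3-[(1S)-1-(tert-butyldimethylsilyloxy)-3-methylbutyl]benzoate, via potassium dione enolate 18 (not isolated)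
Conditions: KOtBu (2.2 equiv), THF, 0 °C → rt; cold 0.5 M HCl to pH 3–4
Reagents that add atoms: none
Why: tert-Butoxide equilibrates the ketone enolates, and the one on the ether-bearing carbon C1', made more acidic by the aryloxy group, adds to the methyl ester carbonyl C6'; loss of methoxide forms the C1'–C6' bond and further base drains the product as the stabilised potassium enolate 18, which acidification returns as 19. The closest known reaction is the Dieckmann (intramolecular Claisen) cyclisation of 5-oxohexanoates to cyclohexane-1,3-diones. Ring B closes in a 6-(enolexo)-exo-trig mode. No stereocentre of the target is created: C1' becomes trigonal in the enol, the methyl-bearing carbon is lost on aromatisation, and the silyl-protected (S)-carbinol carries no hydrogen acidic enough for alkoxide. The step needs chemoselectivity between two ester electrophiles, because the same enolate could close a five-membered benzofuranone onto the ring-A ester; that ester is a tert-butyl ester held between two ortho substituents and should be far less electrophilic than the unhindered methyl ester. The remaining enolates can reach only four-membered rings or a seven-membered ring onto the same hindered benzoate.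

Step 13
Reactants: 19 tert-butyl 2-methoxy-6-[(4-methyl-2,6-dioxocyclohexyl)oxy]-3-[(1S)-1-(tert-butyldimethylsilyloxy)-3-methylbutyl]benzoate
Product: 20 tert-butyl 2-methoxy-6-{[4-methyl-6-oxo-2-(trifluoromethylsulfonyloxy)cyclohex-1-en-1-yl]oxy}-3-[(1S)-1-(tert-butyldimethylsilyloxy)-3-methylbutyl]benzoate
Conditions: Tf2O, pyridine, CH2Cl2, −78 °C → 0 °C
Reagents that add atoms: trifluoromethanesulfonic anhydride, O=S(=O)(OS(=O)(=O)C(F)(F)F)C(F)(F)F
Why: O-Sulfonylation of the enol of a 1,3-dione gives the vinylogous acyl triflate; the dione is symmetric, so either carbonyl gives the same product and only one triflation is possible.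

Step 14
Reactants: 20 tert-butyl 2-methoxy-6-{[4-methyl-6-oxo-2-(trifluoromethylsulfonyloxy)cyclohex-1-en-1-yl]oxy}-3-[(1S)-1-(tert-butyldimethylsilyloxy)-3-methylbutyl]benzoate
Product: 21 tert-butyl 6-[(2-formyl-4-methyl-6-oxocyclohex-1-en-1-yl)oxy]-2-methoxy-3-[(1S)-1-(tert-butyldimethylsilyloxy)-3-methylbutyl]benzoate
Conditions: Pd(OAc)2 (cat.), 1,3-bis(diphenylphosphino)propane, CO (1 atm), Et3SiH (slow addition), Et3N, DMF, 70 °C
Reagents that add atoms: carbon monoxide, [C-]#[O+]
Why: Palladium-catalysed reductive carbonylation (formylation) of an enol triflate: zerovalent palladium formed in situ inserts into the electron-poor vinyl C–OTf bond, CO insertion gives the acylpalladium species and hydride transfer from the silane releases the enal.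

Step 15
Reactants: 21 tert-butyl 6-[(2-formyl-4-methyl-6-oxocyclohex-1-en-1-yl)oxy]-2-methoxy-3-[(1S)-1-(tert-butyldimethylsilyloxy)-3-methylbutyl]benzoate
Product: 22 tert-butyl 6-(2-formyl-6-hydroxy-4-methylphenoxy)-2-methoxy-3-[(1S)-1-(tert-butyldimethylsilyloxy)-3-methylbutyl]benzoate
Conditions: DDQ, 1,4-dioxane, 80 °C
Reagents that add atoms: none
Why: Quinone dehydrogenation of a cyclohexenone to a phenol: hydride abstraction from the dienol tautomer, proton loss and tautomerisation aromatise ring B, while the ring-A benzylic C–H is deactivated by the meta ester and the twisted ortho methoxy group.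

Step 16
Reactants: 22 tert-butyl 6-(2-formyl-6-hydroxy-4-methylphenoxy)-2-methoxy-3-[(1S)-1-(tert-butyldimethylsilyloxy)-3-methylbutyl]benzoate
Product: 24 6-(2-formyl-6-hydroxy-4-methylphenoxy)-2-methoxy-3-[(1S)-1-(tert-butyldimethylsilyloxy)-3-methylbutyl]benzoic acid, via bis(trimethylsilyl) derivative 23 (not isolated)
Conditions: TMSOTf, 2,6-lutidine, CH2Cl2, 0 °C; then aqueous pH 5 buffer
Reagents that add atoms: none
Why: Silyl triflate cleavage of a tert-butyl ester: O-silylation of the ester carbonyl and loss of the tert-butyl group as isobutene give the silyl ester, which hydrolyses on work-up together with the transient aryl silyl ether; the lutidine buffer keeps free strong acid away from the ionisable benzylic ether.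

Step 17
Reactants: 24 6-(2-formyl-6-hydroxy-4-methylphenoxy)-2-methoxy-3-[(1S)-1-(tert-butyldimethylsilyloxy)-3-methylbutyl]benzoic acid
Product: 25 tenellic acid B, 6-(2-formyl-6-hydroxy-4-methylphenoxy)-3-[(1S)-1-hydroxy-3-methylbutyl]-2-methoxybenzoic acid
Conditions: HF·pyridine, pyridine, THF, 0 °C → rt
Reagents that add atoms: none
Why: Fluoride-driven desilylation breaks only the Si–O bond under buffered conditions, so the benzylic C–O bond and its (S) configuration are retained and the aldehyde, phenol and acid are untouched.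

**Compound list**

1 | 4-bromo-3-methoxyphenol | COc1cc(O)ccc1Br | starting material
2 | 2-(4-bromo-3-methoxyphenoxy)tetrahydro-2H-pyran (racemic acetal) | COc1cc(OC2CCCCO2)ccc1Br | intermediate
3 | isovaleraldehyde (3-methylbutanal) | CC(C)CC=O | starting material
4 | [2-methoxy-4-(tetrahydro-2H-pyran-2-yloxy)phenyl]lithium (formed in situ) | [Li]c1ccc(OC2CCCCO2)cc1OC | intermediate
5 | 1-[2-methoxy-4-(tetrahydro-2H-pyran-2-yloxy)phenyl]-3-methylbutan-1-ol (mixture of stereoisomers) | COc1cc(OC2CCCCO2)ccc1C(O)CC(C)C | intermediate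
6 | 1-[2-methoxy-4-(tetrahydro-2H-pyran-2-yloxy)phenyl]-3-methylbutan-1-one (racemic acetal) | COc1cc(OC2CCCCO2)ccc1C(=O)CC(C)C | intermediate
7 | (1S)-1-[2-methoxy-4-(tetrahydro-2H-pyran-2-yloxy)phenyl]-3-methylbutan-1-ol (epimers at the acetal carbon) | COc1cc(OC2CCCCO2)ccc1[C@@H](O)CC(C)C | intermediate
8 | tert-butyl{(1S)-1-[2-methoxy-4-(tetrahydro-2H-pyran-2-yloxy)phenyl]-3-methylbutoxy}dimethylsilane (epimers at the acetal carbon) | COc1cc(OC2CCCCO2)ccc1[C@@H](O[Si](C)(C)C(C)(C)C)CC(C)C | intermediate
9 | {2-methoxy-3-[(1S)-1-(tert-butyldimethylsilyloxy)-3-methylbutyl]-6-(tetrahydro-2H-pyran-2-yloxy)phenyl}lithium (formed in situ) | COc1c([C@@H](O[Si](C)(C)C(C)(C)C)CC(C)C)ccc(OC2CCCCO2)c1[Li] | intermediate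
10 | tert-butyl 2-methoxy-3-[(1S)-1-(tert-butyldimethylsilyloxy)-3-methylbutyl]-6-(tetrahydro-2H-pyran-2-yloxy)benzoate (epimers at the acetal carbon) | COc1c([C@@H](O[Si](C)(C)C(C)(C)C)CC(C)C)ccc(OC2CCCCO2)c1C(=O)OC(C)(C)C | intermediate
11 | tert-butyl 6-hydroxy-2-methoxy-3-[(1S)-1-(tert-butyldimethylsilyloxy)-3-methylbutyl]benzoate | COc1c([C@@H](O[Si](C)(C)C(C)(C)C)CC(C)C)ccc(O)c1C(=O)OC(C)(C)C | intermediate
12 | 3-methylglutaric anhydride | CC1CC(=O)OC(=O)C1 | starting material
13 | 5-methoxy-3-methyl-5-oxopentanoic acid (racemic) | COC(=O)CC(C)CC(=O)O | intermediate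
14 | methyl 5-chloro-3-methyl-5-oxopentanoate (racemic) | COC(=O)CC(C)CC(=O)Cl | intermediate
15 | methyl 6-diazo-3-methyl-5-oxohexanoate (racemic, formed in situ) | COC(=O)CC(C)CC(=O)C=[N+]=[N-] | intermediate
16 | methyl 6-bromo-3-methyl-5-oxohexanoate (racemic) | COC(=O)CC(C)CC(=O)CBr | intermediate
17 | tert-butyl 2-methoxy-6-[(6-methoxy-4-methyl-2,6-dioxohexyl)oxy]-3-[(1S)-1-(tert-butyldimethylsilyloxy)-3-methylbutyl]benzoate (epimers at the chain methyl carbon) | COc1c([C@@H](O[Si](C)(C)C(C)(C)C)CC(C)C)ccc(OCC(=O)CC(C)CC(=O)OC)c1C(=O)OC(C)(C)C | intermediate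
18 | potassium enolate of dione 19 (formed in situ) | COc1c([C@@H](O[Si](C)(C)C(C)(C)C)CC(C)C)ccc(OC2=C([O-])CC(C)CC2=O)c1C(=O)OC(C)(C)C.[K+] | intermediate
19 | tert-butyl 2-methoxy-6-[(4-methyl-2,6-dioxocyclohexyl)oxy]-3-[(1S)-1-(tert-butyldimethylsilyloxy)-3-methylbutyl]benzoate (drawn as the diketone) | COc1c([C@@H](O[Si](C)(C)C(C)(C)C)CC(C)C)ccc(OC2C(=O)CC(C)CC2=O)c1C(=O)OC(C)(C)C | intermediate
20 | tert-butyl 2-methoxy-6-{[4-methyl-6-oxo-2-(trifluoromethylsulfonyloxy)cyclohex-1-en-1-yl]oxy}-3-[(1S)-1-(tert-butyldimethylsilyloxy)-3-methylbutyl]benzoate (epimers at the ring methyl carbon) | COc1c([C@@H](O[Si](C)(C)C(C)(C)C)CC(C)C)ccc(OC2=C(OS(=O)(=O)C(F)(F)F)CC(C)CC2=O)c1C(=O)OC(C)(C)C | intermediate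
21 | tert-butyl 6-[(2-formyl-4-methyl-6-oxocyclohex-1-en-1-yl)oxy]-2-methoxy-3-[(1S)-1-(tert-butyldimethylsilyloxy)-3-methylbutyl]benzoate (epimers at the ring methyl carbon) | COc1c([C@@H](O[Si](C)(C)C(C)(C)C)CC(C)C)ccc(OC2=C(C=O)CC(C)CC2=O)c1C(=O)OC(C)(C)C | intermediate
22 | tert-butyl 6-(2-formyl-6-hydroxy-4-methylphenoxy)-2-methoxy-3-[(1S)-1-(tert-butyldimethylsilyloxy)-3-methylbutyl]benzoate | COc1c([C@@H](O[Si](C)(C)C(C)(C)C)CC(C)C)ccc(Oc2c(O)cc(C)cc2C=O)c1C(=O)OC(C)(C)C | intermediate
23 | trimethylsilyl 6-[2-formyl-4-methyl-6-(trimethylsilyloxy)phenoxy]-2-methoxy-3-[(1S)-1-(tert-butyldimethylsilyloxy)-3-methylbutyl]benzoate (formed in situ) | COc1c([C@@H](O[Si](C)(C)C(C)(C)C)CC(C)C)ccc(Oc2c(O[Si](C)(C)C)cc(C)cc2C=O)c1C(=O)O[Si](C)(C)C | intermediate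
24 | 6-(2-formyl-6-hydroxy-4-methylphenoxy)-2-methoxy-3-[(1S)-1-(tert-butyldimethylsilyloxy)-3-methylbutyl]benzoic acid | COc1c([C@@H](O[Si](C)(C)C(C)(C)C)CC(C)C)ccc(Oc2c(O)cc(C)cc2C=O)c1C(=O)O | intermediate
25 | tenellic acid B, 6-(2-formyl-6-hydroxy-4-methylphenoxy)-3-[(1S)-1-hydroxy-3-methylbutyl]-2-methoxybenzoic acid | COc1c([C@@H](O)CC(C)C)ccc(Oc2c(O)cc(C)cc2C=O)c1C(=O)O | target

**Count**

Total steps: 17. Longest linear sequence: 14 steps (steps 1–7 and 11–17 from 4-bromo-3-methoxyphenol); the bromoketone branch is 3 steps (steps 8–10).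

**Steps most likely to fail**

Step 12. The enolate on the ether-bearing carbon may close onto the ring-A benzoate carbonyl instead of the methyl ester, giving irreversible five-membered ring formation, or the keto ester may condense intermolecularly. The fallback abandons the condensation and joins an intact dione to the phenol. It sets out from phenol 11: commercial 5-methylcyclohexane-1,3-dione is converted by Regitz diazo transfer (p-acetamidobenzenesulfonyl azide, Et3N, MeCN) into 2-diazo-5-methylcyclohexane-1,3-dione F1. Rh2(OAc)4-catalysed O–H insertion of the derived carbenoid into the phenol of 11 (CH2Cl2 or benzene, 40–80 °C) should then give the 2-aryloxy dione directly, returning to the route at 19.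

Step 14. Hydride may be transferred to the vinylpalladium species before CO insertion (simple reduction of the triflate), or the electron-poor double bond of the product may undergo conjugate reduction by the silane. The fallback installs the carbon at the alcohol level without any hydride source. It sets out from triflate 20: Stille coupling with (tributylstannyl)methanol (Pd(PPh3)4, LiCl, 1,4-dioxane, 90 °C) should give tert-butyl 6-{[2-(hydroxymethyl)-4-methyl-6-oxocyclohex-1-en-1-yl]oxy}-2-methoxy-3-[(1S)-1-(tert-butyldimethylsilyloxy)-3-methylbutyl]benzoate F2. Oxidation of its allylic alcohol with MnO2 (CH2Cl2, rt) returns to the route at enal 21.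

Step 15. Enolisation and hydride abstraction on the electron-poor enedione may be slow, and at the temperature then needed the quinone may oxidise the benzylic silyl ether position of ring A. The fallback replaces hydride abstraction by a palladium enolate β-hydride elimination at room temperature. It sets out from enal 21: soft enolisation (TMSOTf, Et3N, CH2Cl2, 0 °C) should give tert-butyl 6-{[2-formyl-4-methyl-6-(trimethylsilyloxy)cyclohexa-1,5-dien-1-yl]oxy}-2-methoxy-3-[(1S)-1-(tert-butyldimethylsilyloxy)-3-methylbutyl]benzoate F3. Saegusa–Ito oxidation (Pd(OAc)2, MeCN, rt) then gives a cross-conjugated dienone that tautomerises to the phenol, returning to the route at 22.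

**Further compounds**

F1 | step 12 | 2-diazo-5-methylcyclohexane-1,3-dione | CC1CC(=O)C(=[N+]=[N-])C(=O)C1
F2 | step 14 | tert-butyl 6-{[2-(hydroxymethyl)-4-methyl-6-oxocyclohex-1-en-1-yl]oxy}-2-methoxy-3-[(1S)-1-(tert-butyldimethylsilyloxy)-3-methylbutyl]benzoate | COc1c([C@@H](O[Si](C)(C)C(C)(C)C)CC(C)C)ccc(OC2=C(CO)CC(C)CC2=O)c1C(=O)OC(C)(C)C
F3 | step 15 | tert-butyl 6-{[2-formyl-4-methyl-6-(trimethylsilyloxy)cyclohexa-1,5-dien-1-yl]oxy}-2-methoxy-3-[(1S)-1-(tert-butyldimethylsilyloxy)-3-methylbutyl]benzoate | COc1c([C@@H](O[Si](C)(C)C(C)(C)C)CC(C)C)ccc(OC2=C(C=O)CC(C)C=C2O[Si](C)(C)C)c1C(=O)OC(C)(C)C
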